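**Retrosynthetic overview**
- Target ⇒ racemic secondary allylic alcohol: the acetate C–O bond is made last, in an enantioconvergent (dynamic kinetic) O-acetylation that fixes the (4R) centre.
- Racemic alcohol ⇒ 4-hydroxy-5-methylcoumarin + racemic C10 1,4-diol: allyl–O(coumarin) ether bond by Mitsunobu alkylation at the primary allylic hydroxyl.
- C10 diol ⇒ (2E)-4-acetoxy-2-methylbut-2-enal + prenyl bromide: linear Barbier prenylation; the (E)-trisubstituted alkene is bought in.
- Coumarin ⇒ 2′-hydroxy-6′-methylacetophenone + diethyl carbonate: the pyranone ring is the only ring built and is closed first; the benzene ring is bought.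

Assumption: 2′-hydroxy-6′-methylacetophenone and (2E)-4-acetoxy-2-methylbut-2-enal (the industrial C5 vitamin A aldehyde) are taken as catalogue chemicals, and acetyl isopropyl carbonate is a pre-formed reagent (AcOH + isopropyl chloroformate).

**Route**

Step 1
Reactants: 1 1-(2-hydroxy-6-methylphenyl)ethan-1-one; 2 diethyl carbonate
Product: 4 4-hydroxy-5-methyl-2H-chromen-2-one, via aryl β-keto ester 3 (not isolated)
Conditions: NaH (3.5 equiv), toluene, 110 °C; then aq. HCl
Reagents that add atoms: none
Why: Claisen-type C-acylation of the methyl ketone enolate by diethyl carbonate followed by lactonisation of the phenoxide onto the new ester (standard 4-hydroxycoumarin synthesis) closes the only ring to be built; no stereocentre is involved.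

Step 2
Reactants: 5 (2E)-4-(acetyloxy)-2-methylbut-2-enal; 6 1-bromo-3-methylbut-2-ene
Product: 8 rac-(2E)-3,7-dimethylocta-2,6-diene-1,4-diol, via silyl ether acetate 7 (not isolated)
Conditions: Cp2TiCl2 (20 mol%), Mn dust, Me3SiCl, 2,4,6-collidine, THF, rt; then MeOH, K2CO3, rt (same flask)
Reagents that add atoms: none
Why: Titanocene(III)-mediated Barbier-type prenylation, in which Cp2TiCl (from Cp2TiCl2/Mn) converts prenyl bromide into a prenyl radical/prenyl–titanium species that attacks the conjugated aldehyde through its unsubstituted CH2 terminus (the linear, α-selective mode known for aryl and α,β-unsaturated aldehydes), Me3SiCl/collidine turns the titanium alkoxide over as silyl ether 7, and in-flask methanolysis removes silyl and acetyl groups; the (E)-alkene comes unchanged from 5 and the new carbinol centre is racemic at this stage.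

Step 3
Reactants: 4 4-hydroxy-5-methyl-2H-chromen-2-one; 8 rac-(2E)-3,7-dimethylocta-2,6-diene-1,4-diol
Product: 9 rac-4-{[(2E)-4-hydroxy-3,7-dimethylocta-2,6-dien-1-yl]oxy}-5-methyl-2H-chromen-2-one
Conditions: PPh3 (1.1 equiv), DIAD (1.1 equiv), THF, 0 °C → rt
Reagents that add atoms: none
Why: Mitsunobu etherification, in which the acidic 4-OH of 4 (pKa about 4) is O-alkylated by SN2 displacement of the oxyphosphonium formed at the unhindered primary allylic hydroxyl of 8, leaving the hindered secondary allylic OH, the alkene geometry and the still racemic C4 centre untouched.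

Step 4
Reactants: 9 rac-4-{[(2E)-4-hydroxy-3,7-dimethylocta-2,6-dien-1-yl]oxy}-5-methyl-2H-chromen-2-one
Product: 11 (2E,4R)-3,7-dimethyl-1-[(5-methyl-2-oxo-2H-chromen-4-yl)oxy]octa-2,6-dien-4-yl acetate, via enone 10 (not isolated)
Conditions: (η5-C5Ph5)Ru(CO)2Cl (5 mol%), KOtBu (5 mol%), planar-chiral (η5-C5Ph5)Fe-fused DMAP catalyst, the antipode that acetylates (R)-1-arylethanols (3 mol%), AcOCO2iPr (1.5 equiv), toluene/t-amyl alcohol, 10 °C → rt
Reagents that add atoms: acetyl isopropyl carbonate, CC(=O)OC(=O)OC(C)C
Why: Proposed new method: a dual-catalytic dynamic kinetic O-acetylation (enantioselective acyl transfer coupled to racemisation), not yet shown for an aryl-free, 2-methyl-substituted allylic carbinol carrying a second alkene and a vinylogous carbonate, in which the chiral acylpyridinium formed from the DMAP catalyst and the acyl carbonate acetylates the (R)-carbinol faster through π-contact with the 1-methylalkenyl group (same spatial pattern OH/π-group/alkyl as in (R)-1-arylethanols) while the Ru alkoxide racemises the slow (S)-carbinol by reversible β-hydride elimination and re-insertion through Ru-bound enone 10, the methyl group on the alkene and the non-dissociating ketone disfavouring 1,4-hydride isomerisation and the acyl carbonate releasing only CO2 and isopropanol so neither catalyst is protonated, so that the (4R) centre is fixed in the C–O acyl-transfer step; the closest known reaction types are Ru/lipase dynamic kinetic resolution of allylic alcohols and Ru/chiral-DMAP dynamic kinetic resolution of aryl alkyl carbinols.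

**Compound list**
1 | 1-(2-hydroxy-6-methylphenyl)ethan-1-one | CC(=O)c1c(O)cccc1C | starting material
2 | diethyl carbonate | CCOC(=O)OCC | starting material
3 | ethyl 3-(2-hydroxy-6-methylphenyl)-3-oxopropanoate (sodium salt in the flask, not isolated) | CCOC(=O)CC(=O)c1c(O)cccc1C | intermediate
4 | 4-hydroxy-5-methyl-2H-chromen-2-one | Cc1cccc2oc(=O)cc(O)c12 | intermediate
5 | (2E)-4-(acetyloxy)-2-methylbut-2-enal | CC(=O)OC/C=C(\C)C=O | starting material
6 | 1-bromo-3-methylbut-2-ene (prenyl bromide) | CC(C)=CCBr | starting material
7 | rac-(2E)-3,7-dimethyl-4-[(trimethylsilyl)oxy]octa-2,6-dien-1-yl acetate (not isolated) | CC(=O)OC/C=C(\C)C(O[Si](C)(C)C)CC=C(C)C | intermediate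
8 | rac-(2E)-3,7-dimethylocta-2,6-diene-1,4-diol | OC/C=C(\C)C(O)CC=C(C)C | intermediate
9 | rac-4-{[(2E)-4-hydroxy-3,7-dimethylocta-2,6-dien-1-yl]oxy}-5-methyl-2H-chromen-2-one | CC(C)=CCC(O)/C(C)=C/COc1cc(=O)oc2cccc(C)c12 | intermediate
10 | 4-{[(2E)-3,7-dimethyl-4-oxoocta-2,6-dien-1-yl]oxy}-5-methyl-2H-chromen-2-one (Ru-bound, not isolated in step 4) | CC(C)=CCC(=O)/C(C)=C/COc1cc(=O)oc2cccc(C)c12 | intermediate
11 | (2E,4R)-3,7-dimethyl-1-[(5-methyl-2-oxo-2H-chromen-4-yl)oxy]octa-2,6-dien-4-yl acetate | CC(=O)O[C@H](CC=C(C)C)/C(C)=C/COc1cc(=O)oc2cccc(C)c12 | target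

**Totals**
Total step count: 4. Longest linear sequence: 3 steps (steps 2, 3, 4); step 1 runs in parallel.

**Three steps most likely to fail**

Step 4 (the proposed new step). The selectivity factor of the chiral acyl-transfer catalyst for this aryl-free carbinol may be too low, and the Ru hydride may isomerise the allylic alcohol to the saturated ketone. The fallback uses known chemistry and sets the centre by hydride transfer instead of acyl transfer. It sets out from 9, which is oxidised with activated MnO2 in CH2Cl2 to enone 10, now isolated. Corey–Bakshi–Shibata reduction with (S)-2-methyl-CBS-oxazaborolidine and catecholborane in toluene at −78 °C (the alkenyl group acting as the large substituent) gives 4-{[(2E,4R)-4-hydroxy-3,7-dimethylocta-2,6-dien-1-yl]oxy}-5-methyl-2H-chromen-2-one F1. Acetylation with Ac2O, pyridine and catalytic DMAP then gives 11, where the route is rejoined.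

Step 2. The prenyl unit may add through its substituted terminus (branched adduct), the enal may undergo pinacol coupling, or the alkene geometry may erode at the titanium ketyl stage. The fallback builds the chain end by olefin metathesis instead of prenyl-metal addition. It sets out from 5, which undergoes Zn-mediated Barbier allylation with allyl bromide in THF/saturated aqueous NH4Cl to give rac-(2E)-4-hydroxy-3-methylhepta-2,6-dien-1-yl acetate F2. Cross-metathesis with excess 2-methylbut-2-ene (Grubbs second-generation catalyst, CH2Cl2, 40 °C) gives rac-(2E)-4-hydroxy-3,7-dimethylocta-2,6-dien-1-yl acetate F3, and K2CO3 in MeOH returns to the route at 8.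

Step 3. The ambident coumarin may be alkylated at C3 or at the lactone oxygen (2-alkoxychromone), and the peri methyl group hinders O4. The fallback reverses the polarity and forms the aryl C4–O bond instead of the allyl C–O bond. It sets out from 4, which is converted with POCl3 (Et3N, 80 °C) into 4-chloro-5-methyl-2H-chromen-2-one F4. Addition–elimination at C4 by the sodium alkoxide of the primary hydroxyl of 8 (NaH, 1 equiv, THF, 0 °C → rt) returns to the route at 9.

**Further compounds**
F1 | step 4 | 4-{[(2E,4R)-4-hydroxy-3,7-dimethylocta-2,6-dien-1-yl]oxy}-5-methyl-2H-chromen-2-one | O[C@H](CC=C(C)C)/C(C)=C/COc1cc(=O)oc2cccc(C)c12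
F2 | step 2 | rac-(2E)-4-hydroxy-3-methylhepta-2,6-dien-1-yl acetate | CC(=O)OC/C=C(\C)C(O)CC=C
F3 | step 2 | rac-(2E)-4-hydroxy-3,7-dimethylocta-2,6-dien-1-yl acetate | CC(=O)OC/C=C(\C)C(O)CC=C(C)C
F4 | step 3 | 4-chloro-5-methyl-2H-chromen-2-one | Cc1cccc2oc(=O)cc(Cl)c12
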